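**Retrosynthetic overview**
- The target comes from its 2,19-bis-TBS ether. The intact butenolide is joined by a B-alkyl Suzuki coupling (C12–C13) of a 9-vinyl decalin with 4-bromofuran-2(5H)-one, and the vinyl group comes from a Stille coupling of the C8=C9 enol triflate.
- C2α-OH, C5α-H and C6α-OH arise together from one double hydroboration of a Δ2,Δ5-diene. C19-OH comes from reduction of the C4 ester, and O6 is acetylated after selective silylation of O2 and O19.
- The Δ2 alkene comes from the C3 ketone (enol triflate, then formate reduction). The C4 quaternary centre and the C8 methyl come from a one-pot double methylation of a 4-carbomethoxy enone, made by bromination and methoxycarbonylation of the enone.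
- Ring order: rings A and B are bought together as (S)-Wieland–Miescher ketone, which supplies C10 and all absolute stereocontrol. No carbocycle is built, and the butenolide ring is bought and joined last.

Assumption: the target is read as 6α-acetoxy-2α,19-dihydroxylabda-8,13-dien-15,16-olide (2R,4S,5R,6S,10S); labdane numbering is used for every decalin (C10 angular carbon, C20 its methyl, α = face opposite C20, C18/C19 = α/β carbon on C4, C17 = methyl on C8).

**Step 1**
Reactants: 1 (S)-(+)-Wieland–Miescher ketone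
Product: 3 (S)-4-bromo-10β-methyl-Δ4-decalin-3,9-dione, via dibromide 2 (not isolated)
Conditions: Br2 (1.05 equiv), CH2Cl2, −10 °C; then Et3N (1.5 equiv), 0 °C → rt
Reagents that add atoms: bromine (BrBr)
Why: Bromine adds across the enone C4=C5 bond and Et3N removes the acidic C4–H with loss of the C5 bromide (bromination–dehydrobromination, E1cB), which gives the α-bromo enone and leaves the C9 ketone and the C10 stereocentre untouched.

**Step 2**
Reactants: 3 (S)-4-bromo-10β-methyl-Δ4-decalin-3,9-dione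
Product: 4 methyl (S)-10β-methyl-3,9-dioxo-Δ4-decalin-4-carboxylate
Conditions: CO (1 atm), MeOH, Et3N, PdCl2(PPh3)2 (5 mol %), DMF, 70 °C
Reagents that add atoms: carbon monoxide ([C-]#[O+]); methanol (CO)
Why: Oxidative addition of zerovalent palladium (formed in situ) into the activated vinyl C–Br bond, CO insertion and methanolysis of the acyl palladium (palladium-catalysed alkoxycarbonylation) give the vinylogous β-keto ester that carries the future C19.

**Step 3**
Reactants: 4 methyl (S)-10β-methyl-3,9-dioxo-Δ4-decalin-4-carboxylate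
Product: 7 methyl 4α,8α,10β-trimethyl-3,9-dioxo-Δ5-decalin-4β-carboxylate (8-epimer tolerated), via sodium dienolate 5 (not isolated), via sodium lithium dianion 6 (not isolated)
Conditions: NaH (1.05 equiv), THF, 0 °C → rt; LiN(iPr)2 (LDA, 1.1 equiv), −78 °C; MeI (4 equiv), −78 °C → rt
Reagents that add atoms: iodomethane (CI)
Why: NaH removes only the γ-proton (C6) of the vinylogous β-keto ester, which masks ring A as its dienolate so that LDA enolises only the C9 ketone toward C8, and MeI then alkylates C8 and, on warming, C4 (deconjugative α-alkylation of an extended enolate) from the α-face opposite the angular methyl, setting C4 (CH3 α, CO2Me β) and moving the alkene to C5=C6.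

**Step 4**
Reactants: 7 methyl 4α,8α,10β-trimethyl-3,9-dioxo-Δ5-decalin-4β-carboxylate
Product: 9 methyl 4α,8α,10β-trimethyl-9-oxo-3-(trifluoromethylsulfonyloxy)-Δ2,Δ5-decalin-4β-carboxylate, via potassium enolate 8 (not isolated)
Conditions: KN(SiMe3)2 (KHMDS, 1.05 equiv), THF, −78 °C; PhNTf2 (1.1 equiv), −78 → 0 °C
Reagents that add atoms: N-phenylbis(trifluoromethanesulfonimide) (O=S(=O)(N(c1ccccc1)S(=O)(=O)C(F)(F)F)C(F)(F)F)
Why: Kinetic deprotonation takes the unhindered C2 methylene of the C3 ketone far faster than the tertiary C8–H next to C9, and O-sulfonylation of that enolate gives the C3 enol triflate (enol triflate formation).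

**Step 5**
Reactants: 9 methyl 4α,8α,10β-trimethyl-9-oxo-3-(trifluoromethylsulfonyloxy)-Δ2,Δ5-decalin-4β-carboxylate
Product: 10 methyl 4α,8α,10β-trimethyl-9-oxo-Δ2,Δ5-decalin-4β-carboxylate
Conditions: Pd(OAc)2 (5 mol %), PPh3 (10 mol %), HCO2H (2 equiv), Et3N (3 equiv), DMF, 60 °C
Reagents that add atoms: none
Why: Palladium-catalysed formate reduction of the vinyl triflate (Cacchi reduction: oxidative addition, formate exchange, loss of CO2, reductive elimination) replaces OTf by H, so the C3 oxygen is removed and the Δ2 alkene is left for later hydration at C2.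

**Step 6**
Reactants: 10 methyl 4α,8α,10β-trimethyl-9-oxo-Δ2,Δ5-decalin-4β-carboxylate
Product: 12 methyl 4α,8,10β-trimethyl-9-(trifluoromethylsulfonyloxy)-Δ2,Δ5,Δ8-decalin-4β-carboxylate, via potassium enolate 11 (not isolated)
Conditions: KN(SiMe3)2 (1.3 equiv), THF, −78 → 0 °C; PhNTf2 (1.4 equiv), 0 °C → rt
Reagents that add atoms: N-phenylbis(trifluoromethanesulfonimide) (O=S(=O)(N(c1ccccc1)S(=O)(=O)C(F)(F)F)C(F)(F)F)
Why: C8 carries the only α-hydrogen of the C9 ketone (C10 is quaternary), so enolisation and triflation (enol triflate formation) give the tetrasubstituted C8=C9 triflate and erase the C8 stereocentre.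

**Step 7**
Reactants: 12 methyl 4α,8,10β-trimethyl-9-(trifluoromethylsulfonyloxy)-Δ2,Δ5,Δ8-decalin-4β-carboxylate
Product: 14 methyl 2α,6α-dihydroxy-4α,8,10β-trimethyl-9-(trifluoromethylsulfonyloxy)-5α-Δ8-decalin-4β-carboxylate, via bis-alkylborane 13 (not isolated)
Conditions: BH3·THF (4 equiv), THF, 0 °C → rt, 16 h; then NaBO3·4H2O, THF/H2O, rt
Reagents that add atoms: sodium perborate ([Na+].[O-]OB=O)
Why: In this double hydroboration–oxidation (Brown) borane adds syn from the α-face, opposite the C10 methyl and the C4β ester, with boron at the less hindered C2 (C3 is neopentyl) and C6 (C5 is fully substituted), so oxidation with retention sets C2 (α-OH), C5 (α-H, trans fusion) and C6 (α-OH) at once while the electron-poor tetrasubstituted enol triflate stays inert.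

**Step 8**
Reactants: 14 methyl 2α,6α-dihydroxy-4α,8,10β-trimethyl-9-(trifluoromethylsulfonyloxy)-5α-Δ8-decalin-4β-carboxylate
Product: 15 2α,6α-dihydroxy-4β-(hydroxymethyl)-4α,8,10β-trimethyl-5α-Δ8-decalin-9-yl trifluoromethanesulfonate
Conditions: iBu2AlH (DIBAL-H, 6 equiv), CH2Cl2, −78 → 0 °C; aq. potassium sodium tartrate work-up
Reagents that add atoms: none
Why: Hydride reduction of the hindered axial methyl ester (ester reduction) gives the C19 primary alcohol without touching the vinyl triflate or any stereocentre.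

**Step 9**
Reactants: 15 2α,6α-dihydroxy-4β-(hydroxymethyl)-4α,8,10β-trimethyl-5α-Δ8-decalin-9-yl trifluoromethanesulfonate
Product: 16 2α-(tert-butyldimethylsilyloxy)-4β-(tert-butyldimethylsilyloxymethyl)-6α-hydroxy-4α,8,10β-trimethyl-5α-Δ8-decalin-9-yl trifluoromethanesulfonate
Conditions: TBSCl (2.3 equiv), imidazole (5 equiv), DMF, 0 °C → rt
Reagents that add atoms: tert-butyldimethylsilyl chloride (CC(C)(C)[Si](C)(C)Cl)
Why: Silyl ether formation is steered by sterics, the primary C19-OH and the unhindered equatorial C2-OH reacting while the C6-OH, flanked by C5 and the C18 methyl, stays free.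

**Step 10**
Reactants: 16 2α-(tert-butyldimethylsilyloxy)-4β-(tert-butyldimethylsilyloxymethyl)-6α-hydroxy-4α,8,10β-trimethyl-5α-Δ8-decalin-9-yl trifluoromethanesulfonate
Product: 17 6α-acetoxy-2α-(tert-butyldimethylsilyloxy)-4β-(tert-butyldimethylsilyloxymethyl)-4α,8,10β-trimethyl-5α-Δ8-decalin-9-yl trifluoromethanesulfonate
Conditions: Ac2O (3 equiv), DMAP (0.2 equiv), pyridine, rt → 40 °C
Reagents that add atoms: acetic anhydride (CC(=O)OC(C)=O)
Why: DMAP-catalysed acylation of the only free, hindered secondary alcohol gives the 6α-acetate with retention at C6.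

**Step 11**
Reactants: 17 6α-acetoxy-2α-(tert-butyldimethylsilyloxy)-4β-(tert-butyldimethylsilyloxymethyl)-4α,8,10β-trimethyl-5α-Δ8-decalin-9-yl trifluoromethanesulfonate
Product: 18 6α-acetoxy-2α-(tert-butyldimethylsilyloxy)-4β-(tert-butyldimethylsilyloxymethyl)-4α,8,10β-trimethyl-9-vinyl-5α-Δ8-decalin
Conditions: CH2=CHSnBu3 (1.5 equiv), Pd(PPh3)4 (5 mol %), LiCl (3 equiv), THF, reflux
Reagents that add atoms: tributyl(vinyl)stannane (C=C[Sn](CCCC)(CCCC)CCCC)
Why: Stille coupling (oxidative addition into the vinyl triflate assisted by LiCl, transmetalation from tin, reductive elimination) installs C11–C12 as a vinyl group on C9.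

**Step 12**
Reactants: 18 6α-acetoxy-2α-(tert-butyldimethylsilyloxy)-4β-(tert-butyldimethylsilyloxymethyl)-4α,8,10β-trimethyl-9-vinyl-5α-Δ8-decalin; 19 4-bromofuran-2(5H)-one
Product: 21 6α-acetoxy-2α,19-bis(tert-butyldimethylsilyloxy)labda-8,13-dien-15,16-olide, via B-alkyl-9-BBN adduct 20 (not isolated)
Conditions: 9-BBN-H (1.5 equiv), THF, 0 °C → rt; then 19 (1.3 equiv), PdCl2(dppf) (dppf = 1,1'-bis(diphenylphosphino)ferrocene, 8 mol %), AsPh3 (8 mol %), Cs2CO3 (3 equiv), DMF/H2O, rt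
Reagents that add atoms: 4-bromofuran-2(5H)-one 19 (BrC1=CC(=O)OC1)
Why: 9-BBN-H hydroborates only the monosubstituted vinyl group at its terminal carbon (the tetrasubstituted ring alkene is inert) and the B-alkyl borane is coupled with the vinyl bromide (B-alkyl Suzuki–Miyaura coupling), which forms C12–C13 and brings in the intact butenolide.

**Step 13**
Reactants: 21 6α-acetoxy-2α,19-bis(tert-butyldimethylsilyloxy)labda-8,13-dien-15,16-olide
Product: 22 6α-acetoxy-2α,19-dihydroxylabda-8,13-dien-15,16-olide (target)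
Conditions: HF·pyridine, pyridine/THF, 0 °C → rt
Reagents that add atoms: none
Why: Fluoride-driven desilylation cleaves both Si–O bonds under mildly acidic conditions that leave the acetate, the butenolide and the tetrasubstituted alkene intact, and no stereocentre is touched.

**Compound list**
1 | (S)-(+)-Wieland–Miescher ketone; (8aS)-8a-methyl-3,4,8,8a-tetrahydronaphthalene-1,6(2H,7H)-dione | C1CCC(=O)[C@@]2(C)CCC(=O)C=C12 | starting material
2 | 4β,5α-dibromo-10β-methyldecalin-3,9-dione (not isolated) | C1CCC(=O)[C@@]2(C)CCC(=O)[C@H](Br)[C@]12Br | intermediate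
3 | (S)-4-bromo-10β-methyl-Δ4-decalin-3,9-dione | C1CCC(=O)[C@@]2(C)CCC(=O)C(Br)=C12 | intermediate
4 | methyl (S)-10β-methyl-3,9-dioxo-Δ4-decalin-4-carboxylate | C1CCC(=O)[C@@]2(C)CCC(=O)C(C(=O)OC)=C12 | intermediate
5 | sodium 3,5-dienolate of 4 (not isolated) | C1CC(=O)[C@@]2(C)CCC([O-])=C(C(=O)OC)C2=C1.[Na+] | intermediate
6 | sodium lithium dianion of 4: ring A dienolate plus C8=C9 enolate (not isolated) | C1C=C([O-])[C@@]2(C)CCC([O-])=C(C(=O)OC)C2=C1.[Na+].[Li+] | intermediate
7 | methyl 4α,8α,10β-trimethyl-3,9-dioxo-Δ5-decalin-4β-carboxylate (major C8 epimer drawn) | C1[C@@H](C)C(=O)[C@@]2(C)CCC(=O)[C@](C)(C(=O)OC)C2=C1 | intermediate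
8 | potassium C2=C3 enolate of 7 (not isolated) | C1[C@@H](C)C(=O)[C@@]2(C)CC=C([O-])[C@](C)(C(=O)OC)C2=C1.[K+] | intermediate
9 | methyl 4α,8α,10β-trimethyl-9-oxo-3-(trifluoromethylsulfonyloxy)-Δ2,Δ5-decalin-4β-carboxylate | C1[C@@H](C)C(=O)[C@@]2(C)CC=C(OS(=O)(=O)C(F)(F)F)[C@](C)(C(=O)OC)C2=C1 | intermediate
10 | methyl 4α,8α,10β-trimethyl-9-oxo-Δ2,Δ5-decalin-4β-carboxylate | C1[C@@H](C)C(=O)[C@@]2(C)CC=C[C@](C)(C(=O)OC)C2=C1 | intermediate
11 | potassium C8=C9 enolate of 10 (not isolated) | C1C(C)=C([O-])[C@@]2(C)CC=C[C@](C)(C(=O)OC)C2=C1.[K+] | intermediate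
12 | methyl 4α,8,10β-trimethyl-9-(trifluoromethylsulfonyloxy)-Δ2,Δ5,Δ8-decalin-4β-carboxylate | C1C(C)=C(OS(=O)(=O)C(F)(F)F)[C@@]2(C)CC=C[C@](C)(C(=O)OC)C2=C1 | intermediate
13 | 2α,6α-bis(boranyl)-5α-H adduct of 12 (not isolated) | B[C@H]1CC(C)=C(OS(=O)(=O)C(F)(F)F)[C@@]2(C)C[C@@H](B)C[C@](C)(C(=O)OC)[C@H]12 | intermediate
14 | methyl 2α,6α-dihydroxy-4α,8,10β-trimethyl-9-(trifluoromethylsulfonyloxy)-5α-Δ8-decalin-4β-carboxylate | O[C@H]1CC(C)=C(OS(=O)(=O)C(F)(F)F)[C@@]2(C)C[C@@H](O)C[C@](C)(C(=O)OC)[C@H]12 | intermediate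
15 | 2α,6α-dihydroxy-4β-(hydroxymethyl)-4α,8,10β-trimethyl-5α-Δ8-decalin-9-yl trifluoromethanesulfonate | O[C@H]1CC(C)=C(OS(=O)(=O)C(F)(F)F)[C@@]2(C)C[C@@H](O)C[C@](C)(CO)[C@H]12 | intermediate
16 | 2α-(tert-butyldimethylsilyloxy)-4β-(tert-butyldimethylsilyloxymethyl)-6α-hydroxy-4α,8,10β-trimethyl-5α-Δ8-decalin-9-yl trifluoromethanesulfonate | O[C@H]1CC(C)=C(OS(=O)(=O)C(F)(F)F)[C@@]2(C)C[C@@H](O[Si](C)(C)C(C)(C)C)C[C@](C)(CO[Si](C)(C)C(C)(C)C)[C@H]12 | intermediate
17 | 6α-acetoxy-2α-(tert-butyldimethylsilyloxy)-4β-(tert-butyldimethylsilyloxymethyl)-4α,8,10β-trimethyl-5α-Δ8-decalin-9-yl trifluoromethanesulfonate | CC(=O)O[C@H]1CC(C)=C(OS(=O)(=O)C(F)(F)F)[C@@]2(C)C[C@@H](O[Si](C)(C)C(C)(C)C)C[C@](C)(CO[Si](C)(C)C(C)(C)C)[C@H]12 | intermediate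
18 | 6α-acetoxy-2α-(tert-butyldimethylsilyloxy)-4β-(tert-butyldimethylsilyloxymethyl)-4α,8,10β-trimethyl-9-vinyl-5α-Δ8-decalin | CC(=O)O[C@H]1CC(C)=C(C=C)[C@@]2(C)C[C@@H](O[Si](C)(C)C(C)(C)C)C[C@](C)(CO[Si](C)(C)C(C)(C)C)[C@H]12 | intermediate
19 | 4-bromofuran-2(5H)-one | BrC1=CC(=O)OC1 | starting material
20 | 9-[2-(decalin-9-yl)ethyl]-9-borabicyclo[3.3.1]nonane from 18, boron on C12 (not isolated) | CC(=O)O[C@H]1CC(C)=C(CCB3C4CCCC3CCC4)[C@@]2(C)C[C@@H](O[Si](C)(C)C(C)(C)C)C[C@](C)(CO[Si](C)(C)C(C)(C)C)[C@H]12 | intermediate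
21 | 6α-acetoxy-2α,19-bis(tert-butyldimethylsilyloxy)labda-8,13-dien-15,16-olide | CC(=O)O[C@H]1CC(C)=C(CCC3=CC(=O)OC3)[C@@]2(C)C[C@@H](O[Si](C)(C)C(C)(C)C)C[C@](C)(CO[Si](C)(C)C(C)(C)C)[C@H]12 | intermediate
22 | 6α-acetoxy-2α,19-dihydroxylabda-8,13-dien-15,16-olide (CNP0231903.1) | CC(=O)O[C@H]1CC(C)=C(CCC2=CC(=O)OC2)[C@@]2(C)C[C@@H](O)C[C@](C)(CO)[C@H]12 | target

**Totals**
Total step count: 13. Longest linear sequence: 13 steps (1 → 22); compound 19 is bought.

**Steps most likely to fail, with fallbacks**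

Step 3 (one-pot dianion double methylation). The risks are C8/C4 mixtures, O-methylation and over-methylation at C8. The fallback sets out from 4 and comes back at 10, and it replaces in-situ masking by a protecting group. Ethylene glycol with p-TsOH (benzene, rt) ketalises only the saturated ketone to give the 9-ethylene ketal of 4 F1. KOtBu/MeI (tBuOH–THF, 0 °C → rt) then methylates C4 alone from the α-face to give the 4α-methyl-Δ5-3-ketone ketal F2. KN(SiMe3)2/PhNTf2 gives the C3 enol triflate F3. Pd(OAc)2/PPh3 with HCO2H and Et3N gives the Δ2,Δ5-diene ketal F4. Aqueous HCl in THF frees the 8-unsubstituted 9-ketone F5. LiN(iPr)2/MeI at −78 °C methylates C8 and delivers 10.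

Step 7 (double hydroboration). The risks are C2/C3 regiochemistry at Δ2 eroded by the allylic ester, a sluggish Δ5 alkene, and loss of triflate during oxidation. The fallback sets out from 12 and comes back at 15; it removes the ester first and uses two boranes of different size. iBu2AlH (CH2Cl2, −78 → 0 °C) reduces 12 to the C19 alcohol F6. 9-BBN-H (2.2 equiv, THF, rt → 50 °C) caps the hydroxyl as its borinate and, being bulky, hydroborates only the Δ2 bond at C2 from the α-face. BH3·THF is then added for the hindered Δ5 bond, giving the mixed borane adduct F7 (not isolated). One NaBO3·4H2O oxidation gives triol 15.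

Step 12 (hydroboration and B-alkyl Suzuki coupling). The risks are the base-sensitive bromobutenolide and slow transmetalation of the hindered alkyl borane. The fallback sets out from 20 and comes back at 21; it swaps boron for zinc and needs no base. Oxidation of 20 with NaBO3·4H2O gives the C12 primary alcohol F8. I2/PPh3/imidazole (CH2Cl2, 0 °C) gives the primary iodide F9. Zn dust with LiCl (THF, 40 °C) gives the alkylzinc iodide F10 (not isolated). Negishi coupling with 19 (Pd(PPh3)4, THF, rt) gives 21.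

**Further compounds**
F1 | step 3 | methyl (S)-9,9-ethylenedioxy-10β-methyl-3-oxo-Δ4-decalin-4-carboxylate | C1CCC2(OCCO2)[C@@]3(C)CCC(=O)C(C(=O)OC)=C13
F2 | step 3 | methyl 9,9-ethylenedioxy-4α,10β-dimethyl-3-oxo-Δ5-decalin-4β-carboxylate | C1CC2(OCCO2)[C@@]3(C)CCC(=O)[C@](C)(C(=O)OC)C3=C1
F3 | step 3 | methyl 9,9-ethylenedioxy-4α,10β-dimethyl-3-(trifluoromethylsulfonyloxy)-Δ2,Δ5-decalin-4β-carboxylate | C1CC2(OCCO2)[C@@]3(C)CC=C(OS(=O)(=O)C(F)(F)F)[C@](C)(C(=O)OC)C3=C1
F4 | step 3 | methyl 9,9-ethylenedioxy-4α,10β-dimethyl-Δ2,Δ5-decalin-4β-carboxylate | C1CC2(OCCO2)[C@@]3(C)CC=C[C@](C)(C(=O)OC)C3=C1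
F5 | step 3 | methyl 4α,10β-dimethyl-9-oxo-Δ2,Δ5-decalin-4β-carboxylate | C1CC(=O)[C@@]2(C)CC=C[C@](C)(C(=O)OC)C2=C1
F6 | step 7 | 4β-(hydroxymethyl)-4α,8,10β-trimethyl-Δ2,Δ5,Δ8-decalin-9-yl trifluoromethanesulfonate | C1C(C)=C(OS(=O)(=O)C(F)(F)F)[C@@]2(C)CC=C[C@](C)(CO)C2=C1
F7 | step 7 | mixed borane adduct of F6: 19-O-(9-BBN) borinate, 2α-(9-BBN), 6α-boranyl, 5α-H | B[C@H]1CC(C)=C(OS(=O)(=O)C(F)(F)F)[C@@]2(C)C[C@@H](B3C4CCCC3CCC4)C[C@](C)(COB3C4CCCC3CCC4)[C@H]12
F8 | step 12 | 6α-acetoxy-2α-(tert-butyldimethylsilyloxy)-4β-(tert-butyldimethylsilyloxymethyl)-9-(2-hydroxyethyl)-4α,8,10β-trimethyl-5α-Δ8-decalin | CC(=O)O[C@H]1CC(C)=C(CCO)[C@@]2(C)C[C@@H](O[Si](C)(C)C(C)(C)C)C[C@](C)(CO[Si](C)(C)C(C)(C)C)[C@H]12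
F9 | step 12 | 6α-acetoxy-2α-(tert-butyldimethylsilyloxy)-4β-(tert-butyldimethylsilyloxymethyl)-9-(2-iodoethyl)-4α,8,10β-trimethyl-5α-Δ8-decalin | CC(=O)O[C@H]1CC(C)=C(CCI)[C@@]2(C)C[C@@H](O[Si](C)(C)C(C)(C)C)C[C@](C)(CO[Si](C)(C)C(C)(C)C)[C@H]12
F10 | step 12 | alkylzinc iodide from F9 (zinc on C12) | CC(=O)O[C@H]1CC(C)=C(CC[Zn]I)[C@@]2(C)C[C@@H](O[Si](C)(C)C(C)(C)C)C[C@](C)(CO[Si](C)(C)C(C)(C)C)[C@H]12
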